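**Retrosynthetic overview**
- Target ⇒ hydrolysis/desilylation and C3 aroylation of the methyl enol ether of the fully alkylated bicyclo[3.3.1]nonane-2,4,9-trione; the aroyl chloride comes from catechol and CO2.
- Bicyclic enol ether ⇒ semipinacol ring expansion (1,2-shift of the C(Me)(homoprenyl) carbon, cyclopentane → cyclohexanone) of a cis-fused hydrindane aldolate made in the same flask by a vinylogous aldol.
- Aldol precursor ⇒ 5-acyl-5-prenylcyclopentanone ⇒ C5 acylation with (E)-3-methoxybut-2-enoic acid, then γ- and C5-prenylation with two equivalents of prenyl bromide (C5 prenyl anti to the ring prenyl).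
- Cyclopentanone ⇒ 2-methylcyclopent-2-enone by asymmetric conjugate addition, trans-selective enolate alkylation and alkene isomerisation.
- Ring order: cyclopentane (from the enone) → ring A as a fused cyclohexenone (aldol) → ring B by 5→6 expansion, which turns the fused bicycle into the bridged one.

Assumption: the target is drawn as one tautomer of an enolised β-triketone, so any tautomer of the final product counts as the target; (E)-3-methoxybut-2-enoic acid is taken as a catalogue compound.

**Step 1**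
Reactants: 1 2-methylcyclopent-2-en-1-one; 2 4-bromo-2-methylbut-1-ene
Product: 5 (S)-trimethyl{[2-methyl-3-(3-methylbut-3-en-1-yl)cyclopent-1-en-1-yl]oxy}silane, via Grignard reagent 3 (not isolated), via magnesium enolate 4 (not isolated)
Conditions: 2, Mg, THF, 40 °C; then 1, Cu(OTf)2 (4 mol %), chiral C2-symmetric imidazolinium chloride (NHC precursor, 5 mol %, enantiomer giving (S)-5), Et2O, −30 °C; then Me3SiCl, Et3N, HMPA, −30 → 0 °C
Reagents that add atoms: chlorotrimethylsilane C[Si](C)(C)Cl
Why: Copper–NHC-catalysed asymmetric conjugate addition of a primary alkyl Grignard reagent to an α-methyl cycloalkenone is an established reaction class; the chiral copper complex adds the chain to one enone face and sets C3 (S), and silylation of the regio-defined magnesium enolate fixes the enolate position.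

**Step 2**
Reactants: 5 (S)-trimethyl{[2-methyl-3-(3-methylbut-3-en-1-yl)cyclopent-1-en-1-yl]oxy}silane; 6 5-bromo-2-methylpent-2-ene
Product: 8 (2R,3S)-2-methyl-3-(3-methylbut-3-en-1-yl)-2-(4-methylpent-3-en-1-yl)cyclopentan-1-one, via lithium enolate 7 (not isolated)
Conditions: MeLi, THF, 0 °C; then 6, HMPA, Bu4NI (10 mol %), −40 °C → rt
Reagents that add atoms: none
Why: Methyllithium cleavage of the silyl enol ether gives the tetrasubstituted lithium enolate regiospecifically, and SN2 enolate alkylation occurs anti to the C3 chain, creating the quaternary centre (2R) with homoprenyl trans and methyl cis to that chain.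

**Step 3**
Reactants: 8 (2R,3S)-2-methyl-3-(3-methylbut-3-en-1-yl)-2-(4-methylpent-3-en-1-yl)cyclopentan-1-one
Product: 9 (2R,3R)-2-methyl-3-(3-methylbut-2-en-1-yl)-2-(4-methylpent-3-en-1-yl)cyclopentan-1-one
Conditions: Co(salen)Cl (3 mol %; trivalent cobalt, salen = N,N′-bis(3,5-di-tert-butylsalicylidene)cyclohexane-1,2-diaminate), PhSiH3 (6 mol %), benzene, rt
Reagents that add atoms: none
Why: Cobalt-hydride hydrogen-atom-transfer alkene isomerisation moves the 1,1-disubstituted terminal alkene by one position into the more stable trisubstituted (prenyl) position under neutral conditions; the ketone, both stereocentres and the already trisubstituted homoprenyl alkene are untouched (the descriptor at C3 changes only by priority).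

**Step 4**
Reactants: 9 (2R,3R)-2-methyl-3-(3-methylbut-2-en-1-yl)-2-(4-methylpent-3-en-1-yl)cyclopentan-1-one; 10 (E)-3-methoxybut-2-enoic acid
Product: 12 (2R,3S)-5-[(E)-3-methoxybut-2-enoyl]-2-methyl-3-(3-methylbut-2-en-1-yl)-2-(4-methylpent-3-en-1-yl)cyclopentan-1-one (C5 epimers/enol form), via acyl imidazolide 11 (not isolated)
Conditions: 10, 1,1′-carbonyldiimidazole, THF, rt; 9, LiN(SiMe3)2 (2.1 equiv), THF, −78 °C, then 11, −78 → −20 °C; aq. NH4Cl
Reagents that add atoms: none
Why: The ketone can enolise only toward C5, and the lithium enolate is C-acylated by the acyl imidazolide while the second equivalent of base traps the β-diketone as its enolate (crossed Claisen condensation); C5 is not yet a fixed stereocentre.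

**Step 5**
Reactants: 12 (2R,3S)-5-[(E)-3-methoxybut-2-enoyl]-2-methyl-3-(3-methylbut-2-en-1-yl)-2-(4-methylpent-3-en-1-yl)cyclopentan-1-one; 13 1-bromo-3-methylbut-2-ene
Product: 15 (2R,3S,5S)-5-[(E)-3-methoxy-7-methylocta-2,6-dienoyl]-2-methyl-3,5-bis(3-methylbut-2-en-1-yl)-2-(4-methylpent-3-en-1-yl)cyclopentan-1-one, via lithium enolate 14 (not isolated)
Conditions: LiN(i-Pr)2 (2.1 equiv), THF, −78 → −40 °C; 13 (1.0 equiv), −78 °C, 1 h; then HMPA, a second portion of 1-bromo-3-methylbut-2-ene (1.5 equiv), −78 °C → rt; aq. NH4Cl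
Reagents that add atoms: 1-bromo-3-methylbut-2-ene CC(C)=CCBr
Why: Hauser-type dianion alkylation that installs two prenyl groups in one flask: the first equivalent of 13 alkylates the more basic γ-carbanion of the methoxy enone to give lithium β-diketonate 14, and the second equivalent (entered above as the atom-adding reagent) C-alkylates C5 of 14 anti to the C3 prenyl group and the cis C2 methyl; this fixes C5 (S) with the acyl branch cis to the C3 prenyl group, which later places that prenyl group on the same face of ring B as the enone bridge.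

**Step 6**
Reactants: 15 (2R,3S,5S)-5-[(E)-3-methoxy-7-methylocta-2,6-dienoyl]-2-methyl-3,5-bis(3-methylbut-2-en-1-yl)-2-(4-methylpent-3-en-1-yl)cyclopentan-1-one
Product: 18 (1R,5S,7S,8R)-2-methoxy-8-methyl-1,5,7-tris(3-methylbut-2-en-1-yl)-8-(4-methylpent-3-en-1-yl)bicyclo[3.3.1]non-2-ene-4,9-dione, via lithium aldolate 16 (not isolated), via iodo aldolate 17 (not isolated)
Conditions: LiN(i-Pr)2 (2.2 equiv), THF, −78 → −30 °C; then I2 (1.05 equiv), THF, −78 → 0 °C; aq. Na2S2O3
Reagents that add atoms: none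
Why: Proposed new method: a one-flask anionic annulation/ring expansion. The γ-lithiated β-methoxy enone (the only enolisable C–H) adds to the cyclopentanone carbonyl in a six-membered vinylogous aldol, cis fusion being forced by the C5 tether, to give aldolate 16; a second equivalent of base regenerates the dienolate, which is far more nucleophilic than the prenyl alkenes, and iodine intercepts it at the γ-carbon next to the carbinol to give 17; the alkoxide then drives a semipinacol 1,2-shift of the electron-rich C(Me)(homoprenyl) ring carbon (not the acyl-bearing C5) onto the iodide-bearing carbon with loss of iodide. This enlarges the cyclopentane to cyclohexanone ring B, creates the C1 quaternary bridgehead (configuration dictated by the bicycle, the migrating carbon retaining its own) and unveils the C9 ketone. The closest known reaction types are the halohydrin-type semipinacol ring expansion of 1-(1-haloalkyl)cycloalkanolates (Tiffeneau–Demjanov-like ketone homologation) and the quasi-Favorskii shift of α-halo ketones; neither has been run as a vinylogous aldol–iodination–shift cascade on a β-alkoxy enone.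

**Step 7**
Reactants: 19 benzene-1,2-diol (catechol)
Product: 20 4-bromobenzene-1,2-diol
Conditions: N-bromosuccinimide, HBF4·OEt2 (cat.), MeCN, −30 °C → rt
Reagents that add atoms: N-bromosuccinimide O=C1CCC(=O)N1Br
Why: Electrophilic aromatic substitution para to a hydroxyl group; acid-promoted N-bromosuccinimide gives clean mono-bromination at C4 of catechol.

**Step 8**
Reactants: 20 4-bromobenzene-1,2-diol
Product: 21 [(4-bromo-1,2-phenylene)bis(oxy)]bis(tert-butyldimethylsilane)
Conditions: t-BuMe2SiCl, imidazole, DMF, rt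
Reagents that add atoms: tert-butyl(chloro)dimethylsilane CC(C)(C)[Si](C)(C)Cl
Why: Imidazole-promoted silylation protects both phenols as silyl ethers so that the arene tolerates organolithium chemistry.

**Step 9**
Reactants: 21 [(4-bromo-1,2-phenylene)bis(oxy)]bis(tert-butyldimethylsilane)
Product: 24 3,4-bis[(tert-butyldimethylsilyl)oxy]benzoyl chloride, via aryllithium 22 (not isolated), via lithium carboxylate 23 (not isolated)
Conditions: n-BuLi, THF, −78 °C; CO2 (g), −78 → 0 °C; evaporate; (COCl)2, DMF (cat.), CH2Cl2, 0 °C → rt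
Reagents that add atoms: carbon dioxide O=C=O; oxalyl chloride O=C(Cl)C(Cl)=O
Why: Bromine–lithium exchange, carboxylation of the aryllithium and direct conversion of the lithium carboxylate with oxalyl chloride (neutral, so the aryl silyl ethers survive) give the aroyl chloride.

**Step 10**
Reactants: 18 (1R,5S,7S,8R)-2-methoxy-8-methyl-1,5,7-tris(3-methylbut-2-en-1-yl)-8-(4-methylpent-3-en-1-yl)bicyclo[3.3.1]non-2-ene-4,9-dione; 24 3,4-bis[(tert-butyldimethylsilyl)oxy]benzoyl chloride
Product: 25 (1R,5R,7S,8R)-3-{3,4-bis[(tert-butyldimethylsilyl)oxy]benzoyl}-2-methoxy-8-methyl-1,5,7-tris(3-methylbut-2-en-1-yl)-8-(4-methylpent-3-en-1-yl)bicyclo[3.3.1]non-2-ene-4,9-dione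
Conditions: lithium 2,2,6,6-tetramethylpiperidide, THF, −78 °C; then 24, −78 → −40 °C
Reagents that add atoms: none
Why: With both bridgeheads quaternary the only acidic C–H is the vinylic C3–H of the β-methoxy enone; the hindered amide base removes it and the vinyllithium is C-acylated by the acid chloride (vinylic lithiation–acylation), without touching any stereocentre.

**Step 11**
Reactants: 25 (1R,5R,7S,8R)-3-{3,4-bis[(tert-butyldimethylsilyl)oxy]benzoyl}-2-methoxy-8-methyl-1,5,7-tris(3-methylbut-2-en-1-yl)-8-(4-methylpent-3-en-1-yl)bicyclo[3.3.1]non-2-ene-4,9-dione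
Product: 26 (1S,5S,7S,8R)-3-(3,4-dihydroxybenzoyl)-4-hydroxy-8-methyl-1,5,7-tris(3-methylbut-2-en-1-yl)-8-(4-methylpent-3-en-1-yl)bicyclo[3.3.1]non-3-ene-2,9-dione (CNP0108469.1)
Conditions: LiOH·H2O, degassed 1,4-dioxane/H2O, 90 °C; then 1 M HCl
Reagents that add atoms: water O
Why: Hydroxide adds to the doubly activated enol-ether carbon and expels methoxide (addition–elimination hydrolysis of a vinylogous ester) and cleaves both phenolic silyl ethers; the product is shielded from retro-Claisen cleavage as its triketone enolate until acidification.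

**Compound list**
1 | 2-methylcyclopent-2-en-1-one | CC1=CCCC1=O | starting material
2 | 4-bromo-2-methylbut-1-ene | CC(=C)CCBr | starting material
3 | (3-methylbut-3-en-1-yl)magnesium bromide | CC(=C)CC[Mg]Br | intermediate
4 | bromomagnesium (S)-2-methyl-3-(3-methylbut-3-en-1-yl)cyclopent-1-en-1-olate | CC1=C(O[Mg]Br)CC[C@@H]1CCC(C)=C | intermediate
5 | (S)-trimethyl{[2-methyl-3-(3-methylbut-3-en-1-yl)cyclopent-1-en-1-yl]oxy}silane | CC1=C(O[Si](C)(C)C)CC[C@@H]1CCC(C)=C | intermediate
6 | 5-bromo-2-methylpent-2-ene | CC(C)=CCCBr | starting material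
7 | lithium (S)-2-methyl-3-(3-methylbut-3-en-1-yl)cyclopent-1-en-1-olate | CC1=C(O[Li])CC[C@@H]1CCC(C)=C | intermediate
8 | (2R,3S)-2-methyl-3-(3-methylbut-3-en-1-yl)-2-(4-methylpent-3-en-1-yl)cyclopentan-1-one | CC(C)=CCC[C@]1(C)[C@@H](CCC(C)=C)CCC1=O | intermediate
9 | (2R,3R)-2-methyl-3-(3-methylbut-2-en-1-yl)-2-(4-methylpent-3-en-1-yl)cyclopentan-1-one | CC(C)=CCC[C@]1(C)[C@@H](CC=C(C)C)CCC1=O | intermediate
10 | (E)-3-methoxybut-2-enoic acid | C/C(OC)=C\C(=O)O | starting material
11 | (E)-1-(1H-imidazol-1-yl)-3-methoxybut-2-en-1-one | C/C(OC)=C\C(=O)n1ccnc1 | intermediate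
12 | (2R,3S)-5-[(E)-3-methoxybut-2-enoyl]-2-methyl-3-(3-methylbut-2-en-1-yl)-2-(4-methylpent-3-en-1-yl)cyclopentan-1-one (C5 epimers/enol form) | CC(C)=CCC[C@]1(C)[C@@H](CC=C(C)C)CC(C(=O)/C=C(\C)OC)C1=O | intermediate
13 | 1-bromo-3-methylbut-2-ene (prenyl bromide) | CC(C)=CCBr | starting material
14 | lithium (4S,5R)-2-[(E)-3-methoxy-7-methylocta-2,6-dienoyl]-5-methyl-4-(3-methylbut-2-en-1-yl)-5-(4-methylpent-3-en-1-yl)cyclopent-1-en-1-olate | CC(C)=CCC[C@]1(C)[C@@H](CC=C(C)C)CC(C(=O)/C=C(\CCC=C(C)C)OC)=C1O[Li] | intermediate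
15 | (2R,3S,5S)-5-[(E)-3-methoxy-7-methylocta-2,6-dienoyl]-2-methyl-3,5-bis(3-methylbut-2-en-1-yl)-2-(4-methylpent-3-en-1-yl)cyclopentan-1-one | CC(C)=CCC[C@]1(C)[C@@H](CC=C(C)C)C[C@@](CC=C(C)C)(C(=O)/C=C(\CCC=C(C)C)OC)C1=O | intermediate
16 | lithium 6-methoxy-1-methyl-2,3a,7-tris(3-methylbut-2-en-1-yl)-1-(4-methylpent-3-en-1-yl)-4-oxo-2,3,3a,4,7,7a-hexahydro-1H-inden-7a-olate (cis-fused; 3a-prenyl and 7a-O cis; 2-prenyl cis to 1-methyl and trans to 3a-prenyl; C7 epimers) | CC(C)=CCC[C@]1(C)[C@@H](CC=C(C)C)C[C@@]2(CC=C(C)C)C(=O)C=C(OC)C(CC=C(C)C)[C@@]12O[Li] | intermediate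
17 | lithium 7-iodo-6-methoxy-1-methyl-2,3a,7-tris(3-methylbut-2-en-1-yl)-1-(4-methylpent-3-en-1-yl)-4-oxo-2,3,3a,4,7,7a-hexahydro-1H-inden-7a-olate (ring stereocentres as in 16) | CC(C)=CCC[C@]1(C)[C@@H](CC=C(C)C)C[C@@]2(CC=C(C)C)C(=O)C=C(OC)C(I)(CC=C(C)C)[C@@]12O[Li] | intermediate
18 | (1R,5S,7S,8R)-2-methoxy-8-methyl-1,5,7-tris(3-methylbut-2-en-1-yl)-8-(4-methylpent-3-en-1-yl)bicyclo[3.3.1]non-2-ene-4,9-dione | CC(C)=CCC[C@]1(C)[C@@H](CC=C(C)C)C[C@]2(CC=C(C)C)C(=O)[C@@]1(CC=C(C)C)C(OC)=CC2=O | intermediate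
19 | benzene-1,2-diol (catechol) | Oc1ccccc1O | starting material
20 | 4-bromobenzene-1,2-diol | Oc1ccc(Br)cc1O | intermediate
21 | [(4-bromo-1,2-phenylene)bis(oxy)]bis(tert-butyldimethylsilane) | CC(C)(C)[Si](C)(C)Oc1ccc(Br)cc1O[Si](C)(C)C(C)(C)C | intermediate
22 | {3,4-bis[(tert-butyldimethylsilyl)oxy]phenyl}lithium | [Li]c1ccc(O[Si](C)(C)C(C)(C)C)c(O[Si](C)(C)C(C)(C)C)c1 | intermediate
23 | lithium 3,4-bis[(tert-butyldimethylsilyl)oxy]benzoate | [Li+].[O-]C(=O)c1ccc(O[Si](C)(C)C(C)(C)C)c(O[Si](C)(C)C(C)(C)C)c1 | intermediate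
24 | 3,4-bis[(tert-butyldimethylsilyl)oxy]benzoyl chloride | ClC(=O)c1ccc(O[Si](C)(C)C(C)(C)C)c(O[Si](C)(C)C(C)(C)C)c1 | intermediate
25 | (1R,5R,7S,8R)-3-{3,4-bis[(tert-butyldimethylsilyl)oxy]benzoyl}-2-methoxy-8-methyl-1,5,7-tris(3-methylbut-2-en-1-yl)-8-(4-methylpent-3-en-1-yl)bicyclo[3.3.1]non-2-ene-4,9-dione | CC(C)=CCC[C@]1(C)[C@@H](CC=C(C)C)C[C@]2(CC=C(C)C)C(=O)[C@@]1(CC=C(C)C)C(OC)=C(C(=O)c1ccc(O[Si](C)(C)C(C)(C)C)c(O[Si](C)(C)C(C)(C)C)c1)C2=O | intermediate
26 | (1S,5S,7S,8R)-3-(3,4-dihydroxybenzoyl)-4-hydroxy-8-methyl-1,5,7-tris(3-methylbut-2-en-1-yl)-8-(4-methylpent-3-en-1-yl)bicyclo[3.3.1]non-3-ene-2,9-dione | CC(C)=CCC[C@]1(C)[C@@H](CC=C(C)C)C[C@]2(CC=C(C)C)C(=O)[C@@]1(CC=C(C)C)C(=O)C(C(=O)c1ccc(O)c(O)c1)=C2O | target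

**Totals**
Total step count: 11. Longest linear sequence: 8 steps (steps 1–6, 10, 11).

**Steps most likely to fail**

Step 6, the proposed new step, can fail through retro-aldol of 16, closure of 17 to an epoxide, or loss of HI from the tertiary iodide instead of the shift. The fallback uses known reaction types with a cationic trigger and sets out from 15. One equivalent of LiN(i-Pr)2 at −78 °C followed by an acetic acid quench gives the isolated hydroxy enone F1 (intramolecular vinylogous aldol of a 3-methoxy-enone dienolate). LiN(i-Pr)2 (2.2 equiv) and Me3SiCl convert it into the bis-silyl dienol ether F2. N-Bromosuccinimide at −78 °C gives the γ-bromo enone F3 (γ-halogenation of a silyl dienol ether). AgBF4 in CH2Cl2 at −40 °C then abstracts bromide and triggers the silver-assisted semipinacol shift with loss of the silyl group, which comes back to the route at 18.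

Step 5 can fail through modest facial selectivity or O-alkylation at C5 when the lithium diketonate 14 is alkylated directly. The fallback sets out from 12. Dianion formation with LiN(i-Pr)2 (2.1 equiv) and one equivalent of 13, then quench, gives the isolated γ-prenylated diketone F4. The C5 prenyl group is then introduced by Tsuji–Trost allylation of the soft β-diketonate with methyl 3-methylbut-2-en-1-yl carbonate, Pd2(dba)3 (zerovalent palladium) and the matched enantiomer of a chiral Trost bisphosphine ligand in THF at rt; this gives linear attack with catalyst-controlled facial selection and comes back to the route at 15.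

Step 2 can fail through E2 loss of HBr from the homoallylic bromide and slow alkylation of the tetrasubstituted enolate. The fallback sets out from 5. A Mukaiyama–Michael addition to acrolein (BF3·OEt2, CH2Cl2, −78 °C, aqueous work-up) builds the quaternary centre anti to the C3 chain and gives the keto aldehyde F5. An aldehyde-selective Wittig reaction with isopropylidenetriphenylphosphorane (from isopropyltriphenylphosphonium iodide and n-BuLi, THF, −78 → 0 °C) then installs the trisubstituted alkene and comes back to the route at 8.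

**Further compounds**
F1 | step 6 | 7a-hydroxy-6-methoxy-1-methyl-2,3a,7-tris(3-methylbut-2-en-1-yl)-1-(4-methylpent-3-en-1-yl)-1,2,3,3a,7,7a-hexahydro-4H-inden-4-one (cis-fused, ring stereocentres as in 16) | CC(C)=CCC[C@]1(C)[C@@H](CC=C(C)C)C[C@@]2(CC=C(C)C)C(=O)C=C(OC)C(CC=C(C)C)[C@@]12O
F2 | step 6 | bis(trimethylsilyl) derivative of F1: 7a-trimethylsilyl ether and 4-trimethylsilyloxy-4,6-diene (silyl dienol ether) | CC(C)=CCC[C@]1(C)[C@@H](CC=C(C)C)C[C@@]2(CC=C(C)C)C(O[Si](C)(C)C)=CC(OC)=C(CC=C(C)C)[C@@]12O[Si](C)(C)C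
F3 | step 6 | 7-bromo-6-methoxy-1-methyl-2,3a,7-tris(3-methylbut-2-en-1-yl)-1-(4-methylpent-3-en-1-yl)-7a-[(trimethylsilyl)oxy]-1,2,3,3a,7,7a-hexahydro-4H-inden-4-one | CC(C)=CCC[C@]1(C)[C@@H](CC=C(C)C)C[C@@]2(CC=C(C)C)C(=O)C=C(OC)C(Br)(CC=C(C)C)[C@@]12O[Si](C)(C)C
F4 | step 5 | (2R,3S)-5-[(E)-3-methoxy-7-methylocta-2,6-dienoyl]-2-methyl-3-(3-methylbut-2-en-1-yl)-2-(4-methylpent-3-en-1-yl)cyclopentan-1-one (C5 epimers/enol form) | CC(C)=CCC[C@]1(C)[C@@H](CC=C(C)C)CC(C(=O)/C=C(\CCC=C(C)C)OC)C1=O
F5 | step 2 | 3-[(1R,2S)-1-methyl-2-(3-methylbut-3-en-1-yl)-5-oxocyclopentyl]propanal | O=CCC[C@]1(C)[C@@H](CCC(C)=C)CCC1=O
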